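## Analysis of the target

The target 17 is a fully O-methylated flavonol. It consists of a 4H-chromen-4-one (pyranone ring C fused to benzo ring A) with methoxy groups at C3, C5, C7 and C8 and a 2-methoxyphenyl group (ring B) at C2. It contains no stereocentre, and the C2–C1' axis is not expected to be configurationally stable, so no stereochemical element has to be controlled. Three groups are sensitive. The γ-pyranone is opened by hydroxide or alkoxide at C2 as long as C2 carries hydrogen. The 5-OMe group peri to the C4 carbonyl is labile towards chelating Lewis acids. Ring A is electron-rich, and its only free position, C6, is open to electrophiles and oxidants. The difficulties are the 5,7,8 oxygenation pattern of ring A (which must not become its 5,6,7 isomer), the oxygen at C3, and the C2–C1' bond, which is crowded by the 3-OMe group on one side and the 2'-OMe group on the other. The strategy rests on that last feature. O3 on ring C and O2' on ring B both stand ortho to the C2–C1' bond, so a single CH2 unit joining them places C2 and C1' at the ends of a seven-membered ring. The two tether oxygens are the ones that end as methoxy groups.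

## Retrosynthetic reasoning

**17 to 16.** The three O–CH3 bonds at O3, O5 and O2' are cut. O3 and O2' are the anchor points of the temporary bridge, and O5 is unmasked by the reagent that removes the bridge. The forward reaction is one exhaustive O-methylation of the triol 16, which includes the two hydroxyls hydrogen-bonded to the C4 carbonyl.

**16 to 15.** O3 and O2' are reconnected through one carbon. The forward step must cleave a formal whose two oxygens are both poor donors (one phenolic, one on an enone), which calls for a boron trihalide. That reagent also removes the peri methyl group at O5, so this is accepted and driven to completion to give one defined triol.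

**15 to 14.** The C2–C1' bond is cut; this is the key disconnection. It is the only carbon–carbon bond between the two halves, and cutting it makes ring B a simple ortho-bromophenol derivative and ring C a chromone with a free C2–H. The alternative of cutting inside ring C would require an ortho-methoxybenzoyl building block and a later oxygenation at C3 of a hindered flavone. Forward, a palladium catalyst must insert into the C–Br bond of 14, cleave the C2–H bond and close the seven-membered dioxepine ring of 15.

**14 to 9 and 13.** The O3–CH2 bond is cut. The chromonol 9 is an acidic enol and the aryl chloromethyl ether 13 is an activated electrophile, so the forward step is an ordinary O-alkylation that builds the unsymmetrical formal without statistical mixtures.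

**13 to 12, and 12 to 10 and 11.** The C–Cl bond of 13 is traced back to the C–S bond of the O,S-acetal 12, and the O–CH2 bond of 12 to the phenol 10 and the α-chloro sulfide 11. This two-stage sequence gives the one-carbon electrophile on a single oxygen.

**9 to 7 (through 8).** The C3–O bond is cut. Oxygen is placed on the chromone 7 before ring B arrives, while C2=C3 is unhindered. The forward step is epoxidation to 8 and acid-induced rearrangement to 9.

**7 to 4 and 5 (through 6).** The O1–C2 and C3–C2 bonds are cut. The acetal 5 supplies C2; condensation with the methyl ketone 4 gives the enaminone 6, and the phenol then closes ring C with loss of the amine.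

**4 to 1 and 2 (through 3).** The aryl–carbonyl bond is cut. Arene 1 is symmetrical, so acylation by 2 can give only ketone 3. Selective loss of one ortho methyl group from 3 then fixes which oxygen becomes O1, and with it the 5,7,8 pattern.

## Alternatives that were turned down

**Alternative 1:** The disconnection is C3–C4 of ring C. Forward, the dialdehyde A2 (rac-3,4,6-trimethoxy-2-[1-(2-methoxyphenyl)-2-oxoethoxy]benzaldehyde) would be reduced by SmI2 in THF to two ketyl radicals that couple intramolecularly to the cis-3,4-diol A1.
- For: six-membered pinacol closures with SmI2 are dependable and cis-selective, and ring C arrives with O3 and O4 in place. On that point it is stronger than the chosen route, which needs a separate hydroxylation (step 3).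
- Against: 17 is flat and achiral, so the three stereocentres of A1 are made only to be destroyed. A1 lies two oxidation levels below a flavonol: the C4 carbinol must be oxidised and C2–C3 dehydrogenated, with two secondary hydroxyls to be told apart, before O3 is methylated. A2 contains an α-aryl-α-aryloxy acetaldehyde that enolises and eliminates easily, and it requires etherification of a hindered, chelated phenol with a secondary benzylic electrophile. The ring A regiochemistry problem is not removed.
- Comparison: the route is longer and redox-wasteful. The chosen strategy keeps every carbon at its final oxidation level from chromone 7 onwards and uses O3 twice, first as tether anchor and then as the methoxy oxygen.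

**Alternative 2:** The disconnection is C5–C6 of ring A, with ring C present beforehand as a 4-pyranone. Forward, the pyranone A4 (methyl 5-methoxy-2-(1-methoxy-2-oxopropyl)-6-(2-methoxyphenyl)-4-oxo-4H-pyran-3-carboxylate) would be treated with excess LiN(iPr)2. The terminal methyl enolate attacks the ester carbonyl, and the cyclic β-diketone enolises to the resorcinol A3.
- For: the closure mirrors polyketide aromatisation, and the 8-OMe group is in place before ring A exists, so the 5,7,8 pattern is unambiguous. This is stronger than the chosen route, whose step 1 depends on a selective demethylation.
- Against: A4 is a pentasubstituted pyranone that already carries ring B, O3 and a stereogenic side chain, and is harder to assemble than 17 itself. The side-chain methine is more acidic than the methyl group, so a dianion is needed on a pyranone that is itself an electrophile towards amide bases and enolates. A3 still needs two O-methylations, one at the chelated 5-OH.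
- Comparison: the hardest problem is moved into the precursor. The chosen route draws ring A from a symmetrical commercial arene in one step and concentrates its risk in one catalytic bond formation.

**Alternative 3:** The disconnection is C4a–C4, C4–C3 and O1–C2, a three-component assembly from the iodophenol A6 (2-iodo-3,5,6-trimethoxyphenol), carbon monoxide A8 and the alkyne A7 (1-ethynyl-2-methoxybenzene). Forward, PdCl2(PPh3)2 in Et2NH under A8 would give an ortho-hydroxyaryl ynone that cyclises in the same flask to the flavone A5.
- For: three bonds and ring C form in one operation from two fragments, by an established reaction. In bond-forming economy and convergency it is clearly stronger than the chosen key step, which forms one bond through a tether that is removed again.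
- Against: A5 carries hydrogen at C3. The missing oxygen would have to be introduced afterwards on a C2=C3 bond shielded by the ortho-substituted ring B, and then methylated. A6 is not a stock compound, and its iodine must enter one specific position of a tetra-oxygenated ring whose two free positions are both activated. Exo cyclisation of the ynone to an aurone is a known side path.
- Comparison: once A6 and the C3 oxygenation are counted, the step count is similar. In place of convergency the chosen route offers a ring A building block made in one step from arene 1, and C3 oxygenation on the unhindered chromone 7, where the new oxygen then serves as the anchor that makes the crowded C2–C1' bond formation intramolecular.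

Key step: step 7

Remark on the chemistry: it is assumed that in step 1 AlCl3 cleaves the methoxy group flanked by the acetyl group and a second methoxy group (C2 of ketone 3) and not the C6 methoxy group, as is general for buttressed ortho-methoxy aryl ketones.

## Route

**Step 1**
Reactants: 1 1,2,3,5-tetramethoxybenzene; 2 acetyl chloride
Product: 4 1-(2-hydroxy-3,4,6-trimethoxyphenyl)ethanone, via 2,3,4,6-tetramethoxyacetophenone 3 (not isolated)
Conditions: AlCl3 (2.5 equiv), CH2Cl2, 0 °C → rt; aq. HCl work-up
Reagents that add atoms: none
Why: Friedel–Crafts acylation at one of the two equivalent free positions (each ortho to two and para to one methoxy group) can give only ketone 3, formed as its AlCl3 chelate. The Lewis acid should then cleave the ortho methoxy group that is pushed out of the ring plane by the neighbouring 3-OMe group, leaving a phenol hydrogen-bonded to the ketone.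

**Step 2**
Reactants: 4 1-(2-hydroxy-3,4,6-trimethoxyphenyl)ethanone; 5 N,N-dimethylformamide dimethyl acetal
Product: 7 5,7,8-trimethoxy-4H-chromen-4-one, via (E)-3-(dimethylamino)-1-(2-hydroxy-3,4,6-trimethoxyphenyl)prop-2-en-1-one 6 (not isolated)
Conditions: neat 5, 95 °C; evaporate; then conc. HCl, CH2Cl2, 40 °C
Reagents that add atoms: none
Why: Condensation of the methyl ketone with the formamide acetal gives the vinylogous amide 6. Acid then triggers conjugate addition of the phenol (6-endo) and loss of dimethylamine, the standard enaminone route to 2,3-unsubstituted chromones.

**Step 3**
Reactants: 7 5,7,8-trimethoxy-4H-chromen-4-one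
Product: 9 3-hydroxy-5,7,8-trimethoxy-4H-chromen-4-one, via rac-2,3-epoxy-5,7,8-trimethoxychroman-4-one 8 (not isolated)
Conditions: DMDO (acetone solution, 2 equiv), CH2Cl2, 0 °C → rt; evaporate; then p-TsOH·H2O (cat.), CH2Cl2, rt
Reagents that add atoms: dimethyldioxirane, CC1(C)OO1
Why: The dioxirane epoxidises the enol-ether-like C2=C3 bond to the racemic cis-fused epoxide 8, whose two stereocentres are transient. Acid opens the epoxide at C2 to the oxocarbenium ion, and loss of H3 should give the chromonol (epoxidation–rearrangement, as used for flavonols from flavones).

**Step 4**
Reactants: 10 2-bromophenol; 11 chloromethyl methyl sulfide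
Product: 12 1-bromo-2-[(methylsulfanyl)methoxy]benzene
Conditions: NaH, NaI (cat.), DMF, 0 °C → rt
Reagents that add atoms: none
Why: Williamson alkylation of the sodium phenoxide by the α-chloro sulfide, with iodide catalysis, gives the methylthiomethyl ether. The aryl bromide is inert under these conditions.

**Step 5**
Reactants: 12 1-bromo-2-[(methylsulfanyl)methoxy]benzene
Product: 13 1-bromo-2-(chloromethoxy)benzene
Conditions: SO2Cl2 (1.05 equiv), CH2Cl2, 0 °C → rt; evaporate, use crude
Reagents that add atoms: sulfuryl chloride, O=S(=O)(Cl)Cl
Why: Chlorinolysis of an O,S-acetal: S-chlorination gives a chlorosulfonium ion that fragments to the oxocarbenium ion, which chloride captures. The by-products are volatile and should be removed on evaporation.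

**Step 6**
Reactants: 9 3-hydroxy-5,7,8-trimethoxy-4H-chromen-4-one; 13 1-bromo-2-(chloromethoxy)benzene
Product: 14 3-[(2-bromophenoxy)methoxy]-5,7,8-trimethoxy-4H-chromen-4-one
Conditions: K2CO3, acetone (dry), rt
Reagents that add atoms: none
Why: O-alkylation of the acidic chromonol by the activated α-chloro ether, the same reaction type as MOM protection of a flavonol 3-OH. Carbonate in a dry aprotic solvent does not attack the pyranone, and the C2–H and C–Br bonds are untouched.

**Step 7**
Reactants: 14 3-[(2-bromophenoxy)methoxy]-5,7,8-trimethoxy-4H-chromen-4-one
Product: 15 5,7,8-trimethoxy-3,2'-(methylenedioxy)flavone (O3 and O2' bridged by CH2 in a seven-membered 1,3-dioxepine ring fused to ring C and ring B)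
Conditions: Pd(OAc)2 (10 mol %), PCy3·HBF4 (20 mol %), PivOH (30 mol %), K2CO3 (2 equiv), DMA (0.02 M), 110 °C, Ar
Reagents that add atoms: none
Why: Pd(OAc)2 is reduced in situ to zerovalent palladium, which inserts into the C–Br bond of 14 to give an arylpalladium bromide of divalent palladium held next to C2 by the O–CH2–O bridge. After exchange of bromide for pivalate, the carboxylate removes the C2 proton while palladium binds C2 (concerted metalation–deprotonation); this C–H is the most acidic in the molecule because C2 is bonded to O1 and is the β-carbon of the enone. Reductive elimination from the resulting eight-membered diaryl palladacycle forms C2–C1' and closes the seven-membered dioxepine ring, so the ring closes by C(sp2)–C(sp2) bond formation between the two ends of a five-atom tether; a Heck-type carbopalladation of C2=C3 followed by base-mediated elimination would give the same product. The closest known reaction type is the palladium-catalysed intramolecular direct arylation of heteroarene C–H bonds by tethered aryl bromides under carbonate/pivalate conditions, which closes five-, six- and seven-membered rings, together with direct C2 arylation of chromones. No stereocentre is formed, and the twisted biaryl of the dioxepine should invert freely. The step needs site selectivity on both partners: the bromine fixes C1', C2 is the only C–H of ring C, and C6–H of ring A cannot be reached through the tether. High dilution should favour ring closure over intermolecular coupling, and the formal, the methyl ethers and the pyranone should tolerate anhydrous carbonate.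

**Step 8**
Reactants: 15 5,7,8-trimethoxy-3,2'-(methylenedioxy)flavone
Product: 16 3,5-dihydroxy-2-(2-hydroxyphenyl)-7,8-dimethoxy-4H-chromen-4-one
Conditions: BCl3 (5 equiv), CH2Cl2, −78 → 0 °C; then aq. HCl/THF, rt
Reagents that add atoms: none
Why: BCl3 cleaves methylene acetals of phenols in preference to ordinary aryl methyl ethers, and the chloromethyl ether left on one oxygen is hydrolysed on work-up. The 5-OMe group peri to the carbonyl is cleaved as well through its six-membered boron chelate, so excess reagent is used to make the triol 16 the single product. The 7- and 8-OMe groups lack such assistance and should survive at 0 °C.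

**Step 9**
Reactants: 16 3,5-dihydroxy-2-(2-hydroxyphenyl)-7,8-dimethoxy-4H-chromen-4-one
Product: 17 3,5,7,8-tetramethoxy-2-(2-methoxyphenyl)-4H-chromen-4-one
Conditions: MeI (excess), K2CO3, DMF, 50 °C, N2
Reagents that add atoms: iodomethane, CI
Why: Williamson O-methylation of all three hydroxyls. The 2'-OH should react first, while the 3-OH and 5-OH chelated to the carbonyl need excess reagent and warming, as in the permethylation of polyhydroxyflavones; nitrogen protects the flavonol anion from autoxidation.

## Compound list

1 | 1,2,3,5-tetramethoxybenzene | COc1cc(OC)c(OC)c(OC)c1 | starting material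
2 | acetyl chloride | CC(=O)Cl | starting material
3 | 2,3,4,6-tetramethoxyacetophenone (as AlCl3 chelate in the flask) | CC(=O)c1c(OC)cc(OC)c(OC)c1OC | intermediate
4 | 1-(2-hydroxy-3,4,6-trimethoxyphenyl)ethanone | CC(=O)c1c(OC)cc(OC)c(OC)c1O | intermediate
5 | N,N-dimethylformamide dimethyl acetal | COC(OC)N(C)C | starting material
6 | (E)-3-(dimethylamino)-1-(2-hydroxy-3,4,6-trimethoxyphenyl)prop-2-en-1-one | CN(C)/C=C/C(=O)c1c(OC)cc(OC)c(OC)c1O | intermediate
7 | 5,7,8-trimethoxy-4H-chromen-4-one | COc1cc(OC)c2c(=O)ccoc2c1OC | intermediate
8 | rac-2,3-epoxy-5,7,8-trimethoxychroman-4-one (cis-fused, one enantiomer drawn) | COc1cc(OC)c2C(=O)[C@@H]3O[C@@H]3Oc2c1OC | intermediate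
9 | 3-hydroxy-5,7,8-trimethoxy-4H-chromen-4-one | COc1cc(OC)c2c(=O)c(O)coc2c1OC | intermediate
10 | 2-bromophenol | Oc1ccccc1Br | starting material
11 | chloromethyl methyl sulfide | CSCCl | starting material
12 | 1-bromo-2-[(methylsulfanyl)methoxy]benzene | CSCOc1ccccc1Br | intermediate
13 | 1-bromo-2-(chloromethoxy)benzene | ClCOc1ccccc1Br | intermediate
14 | 3-[(2-bromophenoxy)methoxy]-5,7,8-trimethoxy-4H-chromen-4-one | COc1cc(OC)c2c(=O)c(OCOc3ccccc3Br)coc2c1OC | intermediate
15 | 5,7,8-trimethoxy-3,2'-(methylenedioxy)flavone (O3–CH2–O2' bridge, seven-membered 1,3-dioxepine) | COc1cc(OC)c2c(=O)c3OCOc4ccccc4-c3oc2c1OC | intermediate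
16 | 3,5-dihydroxy-2-(2-hydroxyphenyl)-7,8-dimethoxy-4H-chromen-4-one | COc1cc(O)c2c(=O)c(O)c(-c3ccccc3O)oc2c1OC | intermediate
17 | 3,5,7,8-tetramethoxy-2-(2-methoxyphenyl)-4H-chromen-4-one | COc1ccccc1-c1oc2c(OC)c(OC)cc(OC)c2c(=O)c1OC | target

## Step count and least certain steps

Total step count: 9. Longest linear sequence: 7 (steps 1, 2, 3, 6, 7, 8, 9); steps 4 and 5 form a two-step side branch that joins at step 6.

**Step 7 (key step).** The seven-membered closure is slower than five- or six-membered direct arylations. Intermolecular arylation and protodebromination may therefore compete, and at 110 °C carbonate with traces of water may open the pyranone at C2 before the C–H bond is cleaved. The fallback sets out from 14 and changes the mechanism of bond formation. Borylation of the bromide (bis(pinacolato)diboron, PdCl2(dppf), KOAc, dioxane, 80 °C) would give 5,7,8-trimethoxy-3-{[2-(4,4,5,5-tetramethyl-1,3,2-dioxaborolan-2-yl)phenoxy]methoxy}-4H-chromen-4-one F1. An intramolecular oxidative Heck-type arylation (Pd(OCOCF3)2, 2,2'-bipyridine, O2, DMSO, 60 °C) would then transfer the aryl group to divalent palladium, add it across C2=C3 and eliminate through the oxygen-bound palladium enolate. This needs neither carbonate nor cleavage of the C2–H bond by a carboxylate, and it comes back to the route at 15.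

**Step 3.** The electrophilic oxidant may attack the electron-rich ring A at C6 in competition with the enone double bond, and the labile epoxide may be opened hydrolytically before it rearranges. The fallback sets out from 7 and avoids any epoxide. Hydrogenation of C2=C3 (H2, Pd/C, EtOAc) would give 5,7,8-trimethoxychroman-4-one F2. α-Nitrosation with isoamyl nitrite in ethanolic HCl would give 3-(hydroxyimino)-5,7,8-trimethoxychroman-4-one F3, which is hydrolysed in the same acidic medium to the 3,4-dione. Its enol tautomer is 9, where the route is rejoined.

**Step 6 (with step 5).** The chelated 3-oxide of 9 is a weak nucleophile, so hydrolysis or self-condensation of the moisture-sensitive electrophile may outrun the alkylation. The fallback sets out from 9 and reverses the roles of the two partners. Alkylation of 9 with 11 (K2CO3, NaI, DMF) would give 5,7,8-trimethoxy-3-[(methylsulfanyl)methoxy]-4H-chromen-4-one F4. Chlorinolysis at sulfur (SO2Cl2, CH2Cl2, −78 °C, where attack on ring A should be much slower) would give 3-(chloromethoxy)-5,7,8-trimethoxy-4H-chromen-4-one F5. This is then displaced by the more nucleophilic, unhindered phenoxide of 10 (K2CO3, acetone), coming back at 14.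

**Step 8.** Cleavage may be unselective: further methyl ethers may be lost on prolonged exposure, or the transient chloromethyl ether may alkylate ring A at C6. The step also loads step 9 with the slow methylation of a chelated 5-OH. The fallback sets out from 15 and replaces the boron halide by a thiol-assisted transacetalisation (BF3·OEt2, ethane-1,2-dithiol, CH2Cl2, 0 °C → rt). This carries off the formal carbon as a dithioacetal, leaves every methyl ether in place and would give 3-hydroxy-2-(2-hydroxyphenyl)-5,7,8-trimethoxy-4H-chromen-4-one F6. Methylation of its two hydroxyls (MeI, K2CO3, acetone) comes back to the route at the target 17 and bypasses 16.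

## Further compounds

F1 | step 7 | 5,7,8-trimethoxy-3-{[2-(4,4,5,5-tetramethyl-1,3,2-dioxaborolan-2-yl)phenoxy]methoxy}-4H-chromen-4-one | COc1cc(OC)c2c(=O)c(OCOc3ccccc3B3OC(C)(C)C(C)(C)O3)coc2c1OC
F2 | step 3 | 5,7,8-trimethoxychroman-4-one | COc1cc(OC)c2C(=O)CCOc2c1OC
F3 | step 3 | 3-(hydroxyimino)-5,7,8-trimethoxychroman-4-one (oxime geometry not defined) | COc1cc(OC)c2C(=O)C(=NO)COc2c1OC
F4 | step 6 | 5,7,8-trimethoxy-3-[(methylsulfanyl)methoxy]-4H-chromen-4-one | COc1cc(OC)c2c(=O)c(OCSC)coc2c1OC
F5 | step 6 | 3-(chloromethoxy)-5,7,8-trimethoxy-4H-chromen-4-one | COc1cc(OC)c2c(=O)c(OCCl)coc2c1OC
F6 | step 8 | 3-hydroxy-2-(2-hydroxyphenyl)-5,7,8-trimethoxy-4H-chromen-4-one | COc1cc(OC)c2c(=O)c(O)c(-c3ccccc3O)oc2c1OC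
A1 | alternative 1 | rac-(2,3-trans,3,4-cis)-5,7,8-trimethoxy-2-(2-methoxyphenyl)chromane-3,4-diol | COc1ccccc1[C@H]1Oc2c(OC)c(OC)cc(OC)c2[C@H](O)[C@@H]1O
A2 | alternative 1 | rac-3,4,6-trimethoxy-2-[1-(2-methoxyphenyl)-2-oxoethoxy]benzaldehyde | COc1ccccc1C(C=O)Oc1c(C=O)c(OC)cc(OC)c1OC
A3 | alternative 2 | 5,7-dihydroxy-3,8-dimethoxy-2-(2-methoxyphenyl)-4H-chromen-4-one | COc1ccccc1-c1oc2c(OC)c(O)cc(O)c2c(=O)c1OC
A4 | alternative 2 | rac-methyl 5-methoxy-2-(1-methoxy-2-oxopropyl)-6-(2-methoxyphenyl)-4-oxo-4H-pyran-3-carboxylate | COC(=O)c1c(C(OC)C(C)=O)oc(-c2ccccc2OC)c(OC)c1=O
A5 | alternative 3 | 5,7,8-trimethoxy-2-(2-methoxyphenyl)-4H-chromen-4-one | COc1ccccc1-c1cc(=O)c2c(OC)cc(OC)c(OC)c2o1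
A6 | alternative 3 | 2-iodo-3,5,6-trimethoxyphenol | COc1cc(OC)c(OC)c(O)c1I
A7 | alternative 3 | 1-ethynyl-2-methoxybenzene | COc1ccccc1C#C
A8 | alternative 3 | carbon monoxide | [C-]#[O+]
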